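**Assumptions:** The target is made as the free base. Numbered compounds are substrates, intermediates and skeleton-contributing building blocks; protecting-group and heteroatom reagents are given by name and SMILES in the "Reagents that add atoms" line. O-(tert-Butyldiphenylsilyl)hydroxylamine is taken as commercial (otherwise one step from NH2OH·HCl and TBDPSCl).

## Retrosynthetic overview

1. Broussonetine S ⇐ global deprotection (LiAlH4, then H2/Pd–HCl) of the fully protected N-hydroxypyrrolidine 14, which already carries the whole C13 side chain.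
2. C5–C1' bond plus the C5 and C1' stereocentres ⇐ new step: stereoretentive addition of a (−)-sparteine-generated α-lithio O-alkyl carbamate (from 13) to the cyclic nitrone 4.
3. Nitrone 4 (the only ring, formed first) ⇐ 2,3,5-tri-O-benzyl-D-arabinofuranose by intramolecular oxime N-alkylation with double inversion at C4.
4. Chain 13 ⇐ (S)-epichlorohydrin as the C9'–C11' linchpin (sets C10'), opened first by the Grignard of 8-bromooctyl carbamate, then by vinyl Grignard, followed by hydroboration.

## Route

**Step 1**
Reactants: 1, 2,3,5-tri-O-benzyl-D-arabinofuranose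
Product: 2, 2,3,5-tri-O-benzyl-D-arabinose O-(tert-butyldiphenylsilyl) oxime (open chain, (2R,3R,4R), free 4-OH, E/Z mixture)
Conditions: TBDPSONH2, PPTS (cat.), MgSO4, toluene, reflux
Reagents that add atoms: O-(tert-butyldiphenylsilyl)hydroxylamine, NO[Si](c1ccccc1)(c1ccccc1)C(C)(C)C
Why: Oxime condensation on the open-chain aldehyde form of the lactol frees the C4 hydroxyl without touching any stereocentre.

**Step 2**
Reactants: 2, the O-TBDPS oxime
Product: 3, 2,3,5-tri-O-benzyl-4-deoxy-4-iodo-L-xylose O-(tert-butyldiphenylsilyl) oxime ((2R,3S,4S), C4 inverted)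
Conditions: I2, PPh3, imidazole, toluene, 80 °C
Reagents that add atoms: iodine, II
Why: Garegg–Samuelsson (Appel-type) iodination displaces the alkoxyphosphonium by iodide in an SN2 step, inverting C4.

**Step 3**
Reactants: 3, the 4-iodo oxime
Product: 4, (3R,4R,5R)-3,4-bis(benzyloxy)-5-[(benzyloxy)methyl]-3,4-dihydro-2H-pyrrole 1-oxide (D-arabino cyclic nitrone)
Conditions: TBAF, toluene/THF, reflux
Reagents that add atoms: none
Why: Fluoride desilylation releases the oximate, whose nitrogen displaces iodide in a 5-exo-tet SN2 (intramolecular oxime N-alkylation); this second inversion restores the D-arabino configuration at C5 and forms the pyrrolidine ring.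

**Step 4**
Reactants: 5, 8-bromooctan-1-ol
Product: 6, 8-bromooctyl N,N-diisopropylcarbamate
Conditions: iPr2NCOCl, Et3N, DMAP (cat.), CH2Cl2, reflux
Reagents that add atoms: N,N-diisopropylcarbamoyl chloride, ClC(=O)N(C(C)C)C(C)C
Why: O-Carbamoylation installs a hindered carbamate that is inert to Grignard, borane and base chemistry and later serves as the directing group for the Hoppe lithiation.

**Step 5**
Reactants: 6, 8-bromooctyl N,N-diisopropylcarbamate; 7, (S)-epichlorohydrin
Product: 8, (S)-11-chloro-10-hydroxyundecyl N,N-diisopropylcarbamate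
Conditions: 6, Mg, I2 (cat.), THF, rt→40 °C; then 7, CuI (10 mol %), THF, −40→−20 °C
Reagents that add atoms: none (all heavy atoms come from 6 and 7)
Why: Cu(I)-catalysed Grignard opening of the epoxide at its CH2 terminus leaves the stereocentre (future C10') untouched, so it is taken intact from (S)-epichlorohydrin.

**Step 6**
Reactants: 8, the chlorohydrin
Product: 9, 9-[(2S)-oxiran-2-yl]nonyl N,N-diisopropylcarbamate
Conditions: K2CO3, MeOH, rt
Reagents that add atoms: none
Why: Intramolecular Williamson closure onto the CH2Cl carbon forms the terminal epoxide without breaking any bond at the stereocentre.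

**Step 7**
Reactants: 9, the (S)-epoxide; 10, vinylmagnesium bromide
Product: 11, (S)-10-hydroxytridec-12-en-1-yl N,N-diisopropylcarbamate
Conditions: 10, CuI (15 mol %), THF, −40→−20 °C
Reagents that add atoms: vinylmagnesium bromide (compound 10), C=C[Mg]Br
Why: Cu-catalysed vinyl Grignard opening at the unsubstituted epoxide carbon gives the homoallylic alcohol with the carbinol configuration unchanged.

**Step 8**
Reactants: 11, the homoallylic alcohol
Product: 12, (S)-10,13-dihydroxytridecyl N,N-diisopropylcarbamate
Conditions: 9-BBN (2.5 equiv), THF, 0 °C→rt; then 3 M NaOH, 30 % H2O2, 0 °C→rt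
Reagents that add atoms: hydrogen peroxide, OO (9-BBN delivers H only)
Why: Anti-Markovnikov hydroboration–oxidation of the terminal alkene gives the primary alcohol (C13') and completes the 1,4-diol; the carbamate is inert.

**Step 9**
Reactants: 12, the diol
Product: 13, (S)-10,13-bis[(tert-butyldimethylsilyl)oxy]tridecyl N,N-diisopropylcarbamate
Conditions: TBSCl (2.5 equiv), imidazole, DMF, rt
Reagents that add atoms: tert-butyldimethylsilyl chloride, CC(C)(C)[Si](C)(C)Cl
Why: Silylation gives ethers that tolerate s-BuLi at −78 °C and LiAlH4 and are removed in the final acidic hydrogenolysis.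

**Step 10 (key step, new)**
Reactants: 13, the bis-TBS carbamate (1.3 equiv); 4, the cyclic nitrone (1.0 equiv)
Product: 14, (1R,10S)-1-[(2R,3R,4R,5R)-3,4-bis(benzyloxy)-5-[(benzyloxy)methyl]-1-hydroxypyrrolidin-2-yl]-10,13-bis[(tert-butyldimethylsilyl)oxy]tridecyl N,N-diisopropylcarbamate
Conditions: 13, s-BuLi (1.25 equiv), (−)-sparteine (1.3 equiv), Et2O, −78 °C, 5 h; then 4 in Et2O/toluene, −78 °C, 3 h; MeOH, aq NH4Cl
Reagents that add atoms: none
Why: Proposed new method: stereoretentive 1,2-addition of a configurationally stable, sparteine-complexed α-lithio O-alkyl carbamate to a cyclic aldonitrone — s-BuLi/(−)-sparteine removes the pro-S α-proton of 13, the nitrone oxygen coordinates lithium and the carbanion is delivered by a four-centre SE2-retention pathway (giving 1'R) to the nitrone carbon on the face anti to the adjacent C3–OBn (giving the 2,3-trans, all-trans 5R ring), so C1' is reagent-controlled and C5 substrate-controlled while the C5–C1' bond is formed; the closest known reactions are Hoppe carbanion additions to aldehydes, ketones and CO2 with retention, and Grignard/organolithium additions to this same nitrone with 2,3-trans selectivity.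

**Step 11**
Reactants: 14, the carbamate adduct
Product: 15, (1R,10S)-1-[(2R,3R,4R,5R)-3,4-bis(benzyloxy)-5-[(benzyloxy)methyl]-1-hydroxypyrrolidin-2-yl]-10,13-bis[(tert-butyldimethylsilyl)oxy]tridecan-1-ol
Conditions: LiAlH4 (excess), THF, reflux; Rochelle salt work-up
Reagents that add atoms: none
Why: Standard hydride cleavage of the hindered N,N-diisopropylcarbamate frees the C1' alcohol with retention (the C–O bond is not broken); it is run on the N–OH compound so that any O→O carbamoyl shift still gives a cleavable N–O–carbamate, whereas a free N–H could trap the group as a urea.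

**Step 12**
Reactants: 15, the N-hydroxy alcohol
Product: 16, Broussonetine S, (2R,3R,4R,5R)-2-(hydroxymethyl)-5-[(1R,10S)-1,10,13-trihydroxytridecyl]pyrrolidine-3,4-diol
Conditions: H2 (1 atm), 10 % Pd/C, MeOH, 6 M HCl, rt, 24–48 h; then Dowex 50W-X8 (H+), elute aq NH3
Reagents that add atoms: none
Why: Pd-catalysed hydrogenolysis removes the three benzyl ethers and cleaves the N–O bond while HCl/MeOH removes both TBS ethers, with no stereocentre involved.

## Compound list

1 | 2,3,5-tri-O-benzyl-D-arabinofuranose | OC1O[C@H](COCc2ccccc2)[C@@H](OCc2ccccc2)[C@@H]1OCc1ccccc1 | starting material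
2 | 2,3,5-tri-O-benzyl-D-arabinose O-TBDPS oxime | O[C@H](COCc1ccccc1)[C@@H](OCc1ccccc1)[C@H](OCc1ccccc1)C=NO[Si](c1ccccc1)(c1ccccc1)C(C)(C)C | intermediate
3 | 2,3,5-tri-O-benzyl-4-deoxy-4-iodo-L-xylose O-TBDPS oxime | I[C@@H](COCc1ccccc1)[C@@H](OCc1ccccc1)[C@H](OCc1ccccc1)C=NO[Si](c1ccccc1)(c1ccccc1)C(C)(C)C | intermediate
4 | (3R,4R,5R)-3,4-bis(benzyloxy)-5-[(benzyloxy)methyl]-3,4-dihydro-2H-pyrrole 1-oxide | C1=[N+]([O-])[C@H](COCc2ccccc2)[C@@H](OCc2ccccc2)[C@@H]1OCc1ccccc1 | intermediate
5 | 8-bromooctan-1-ol | OCCCCCCCCBr | starting material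
6 | 8-bromooctyl N,N-diisopropylcarbamate | BrCCCCCCCCOC(=O)N(C(C)C)C(C)C | intermediate
7 | (S)-epichlorohydrin | ClC[C@@H]1CO1 | starting material
8 | (S)-11-chloro-10-hydroxyundecyl N,N-diisopropylcarbamate | ClC[C@@H](O)CCCCCCCCCOC(=O)N(C(C)C)C(C)C | intermediate
9 | 9-[(2S)-oxiran-2-yl]nonyl N,N-diisopropylcarbamate | C1[C@@H](O1)CCCCCCCCCOC(=O)N(C(C)C)C(C)C | intermediate
10 | vinylmagnesium bromide | C=C[Mg]Br | starting material
11 | (S)-10-hydroxytridec-12-en-1-yl N,N-diisopropylcarbamate | C=CC[C@@H](O)CCCCCCCCCOC(=O)N(C(C)C)C(C)C | intermediate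
12 | (S)-10,13-dihydroxytridecyl N,N-diisopropylcarbamate | OCCC[C@@H](O)CCCCCCCCCOC(=O)N(C(C)C)C(C)C | intermediate
13 | (S)-10,13-bis[(tert-butyldimethylsilyl)oxy]tridecyl N,N-diisopropylcarbamate | CC(C)(C)[Si](C)(C)OCCC[C@@H](O[Si](C)(C)C(C)(C)C)CCCCCCCCCOC(=O)N(C(C)C)C(C)C | intermediate
14 | (1R,10S)-1-[(2R,3R,4R,5R)-3,4-bis(benzyloxy)-5-[(benzyloxy)methyl]-1-hydroxypyrrolidin-2-yl]-10,13-bis(TBSO)tridecyl N,N-diisopropylcarbamate | CC(C)(C)[Si](C)(C)OCCC[C@@H](O[Si](C)(C)C(C)(C)C)CCCCCCCC[C@@H](OC(=O)N(C(C)C)C(C)C)[C@H]1N(O)[C@H](COCc2ccccc2)[C@@H](OCc2ccccc2)[C@@H]1OCc1ccccc1 | intermediate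
15 | (1R,10S)-1-[(2R,3R,4R,5R)-3,4-bis(benzyloxy)-5-[(benzyloxy)methyl]-1-hydroxypyrrolidin-2-yl]-10,13-bis(TBSO)tridecan-1-ol | CC(C)(C)[Si](C)(C)OCCC[C@@H](O[Si](C)(C)C(C)(C)C)CCCCCCCC[C@@H](O)[C@H]1N(O)[C@H](COCc2ccccc2)[C@@H](OCc2ccccc2)[C@@H]1OCc1ccccc1 | intermediate
16 | Broussonetine S | OCCC[C@@H](O)CCCCCCCC[C@@H](O)[C@H]1N[C@H](CO)[C@@H](O)[C@@H]1O | target

## Summary

**Total steps:** 12 (nitrone branch, steps 1–3; chain branch, steps 4–9; union and endgame, steps 10–12).

**Longest linear sequence:** 9 steps (steps 4–12, from 8-bromooctan-1-ol).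

**Steps most likely to fail, with fallbacks:**

1. **Step 10 (proposed new nitrone addition).** Risks are sluggish addition of the hindered sparteine-bound carbanion, nitrone α-deprotonation, or loss of configuration on warming. Fallback (known chemistry, different bond construction):
   - add vinylmagnesium bromide to nitrone 4 (established 2,3-trans addition);
   - reduce the N–O bond with Zn/AcOH and protect nitrogen as N-Cbz;
   - ozonolyse to the pyrrolidine-2-carbaldehyde;
   - add the C2'–C13' alkylmagnesium bromide (made by the same epichlorohydrin sequence);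
   - set 1'R by Dess–Martin oxidation and diastereoselective hydride reduction of the α-amino ketone (choosing a chelating or a Felkin-type reductant), with Mitsunobu inversion as a backup.

2. **Step 11 (LiAlH4 removal of the diisopropylcarbamate next to the N-hydroxy group).** Risks are incomplete cleavage or carbamoyl migration. Fallback: build the chain with Hoppe's acid/base-labile Cby carbamate (2,2,4,4-tetramethyl-1,3-oxazolidine-3-carbonyl chloride in step 4). It directs the same sparteine lithiation and is removed with MeSO3H/MeOH then Ba(OH)2 (which also removes the TBS groups) before hydrogenolysis.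

3. **Steps 2–3 (iodination with inversion and nitrone ring closure).** Risks are elimination or low yield at the hindered secondary centre. Fallback: reach the same nitrone 4 by the single-inversion route from 2,3,5-tri-O-benzyl-L-xylofuranose (O-silyl oxime, C4 mesylate, then fluoride-induced cyclisation), which avoids the secondary iodide.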